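Locants: quinolizidin-2-one numbering (C1, C2=O, C3, C4, N5, C6–C9, C9a) for the half made first, primed for the second; the macrocycle is C9–(CH2)5–C1′ plus C9′–(CH2)5–C1.
Retrosynthesis: one alkene is put back into each five-carbon bridge; C9′–CH2 (allylic) and C1′–C9a′ are cut together, then C9–CH2 and C1–C9a likewise, so both halves fall back on one N-(2-methyl-3-oxoalkenyl)piperidin-2-one made from piperidin-2-one, methyl methacrylate and a pentenyl Grignard reagent.
Enabling feature: C9 is β to N5 and α to C9a, and C9a lies one six-membered chair away from C1 of the ketone arm N5–C4–C3–C2(=O)–C1; with C9a stored as a lactam carbonyl, reduction gives the enamine N5–C9a=C9, C-allylation at C9 makes C9a an iminium carbon, and the ketone enol closes C1–C9a (Mannich).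
Forward: monomer → allylic acetate and allylic silyl ether (cross-metathesis) → intermolecular enamine allylation/Mannich builds the first quinolizidinone → terminus to acetate → the same event run intramolecularly closes a 20-membered ring at C9′–CH2, and the transannular Mannich contracts it to the 16-membered ring and the second quinolizidinone → hydrogenation of both alkenes.
Stereochemistry: the target is centrosymmetric (meso), so racemic material is used; in each half C9a is set anti to the C9 chain in the Mannich chair, and C1/C3 settle by enolization to the trans-fused isomer with equatorial C9 chain and C3 methyl and axial C1 chain; the unlike pairing of the halves is not biased by the substrate and is taken from the acid-equilibrated macrocycle mixture by chromatography, the like (C2) isomer being recycled.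
Key step: step 9

Remark: SMILES of racemates show one enantiomer; centres that are still mobile (the CHMe beside an open-chain ketone, C9′ of an iminium ion) are left undefined; pent-4-en-1-ylmagnesium bromide is taken as the commercial THF solution.

Step 1
Reactants: 1 piperidin-2-one; 2 methyl methacrylate
Product: 3 methyl 2-methyl-3-(2-oxopiperidin-1-yl)propanoate (racemic)
Conditions: t-BuOK (10 mol%), THF, 50 °C
Reagents that add atoms: none
Why: Base-catalysed aza-Michael addition of the lactam N–H to the methacrylate, the lactam anion being regenerated by proton transfer to the ester enolate; the new CHMe centre (future C3) may be racemic because it is re-equilibrated after each Mannich closure.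

Step 2
Reactants: 3 methyl 2-methyl-3-(2-oxopiperidin-1-yl)propanoate
Product: 4 N-methoxy-N,2-dimethyl-3-(2-oxopiperidin-1-yl)propanamide (racemic)
Conditions: MeNH(OMe)·HCl, i-PrMgCl, THF, −20 → 0 °C
Reagents that add atoms: N,O-dimethylhydroxylamine hydrochloride, CNOC.Cl
Why: Weinreb amide formation by aminolysis of the methyl ester with the chloromagnesium amide of N,O-dimethylhydroxylamine; the tertiary lactam is far less electrophilic than the ester at this temperature.

Step 3
Reactants: 4 N-methoxy-N,2-dimethyl-3-(2-oxopiperidin-1-yl)propanamide; 5 pent-4-en-1-ylmagnesium bromide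
Product: 6 1-(2-methyl-3-oxooct-7-en-1-yl)piperidin-2-one (racemic)
Conditions: THF, 0 °C; aq. NH4Cl
Reagents that add atoms: none
Why: Weinreb ketone synthesis, in which the Grignard reagent adds once to give a magnesium chelate that collapses to the ketone only on work-up; the Weinreb amide reacts well before the tertiary lactam at 0 °C.

Step 4
Reactants: 6 1-(2-methyl-3-oxooct-7-en-1-yl)piperidin-2-one; 7 (Z)-but-2-ene-1,4-diyl diacetate
Product: 8 (2E)-8-methyl-7-oxo-9-(2-oxopiperidin-1-yl)non-2-en-1-yl acetate (racemic)
Conditions: second-generation Grubbs catalyst RuCl2(=CHPh)(PCy3)(H2IMes) (5 mol%), 7 (3 equiv), CH2Cl2, 40 °C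
Reagents that add atoms: none
Why: Olefin cross-metathesis of a terminal alkene with a symmetrical allylic diacetate used in excess; the alkene geometry is of no consequence because the π-allyl complex equilibrates and the alkene is hydrogenated at the end.

Step 5
Reactants: 6 1-(2-methyl-3-oxooct-7-en-1-yl)piperidin-2-one; 9 allyloxy(tert-butyl)dimethylsilane
Product: 10 1-[(7E)-9-(tert-butyldimethylsilyloxy)-2-methyl-3-oxonon-7-en-1-yl]piperidin-2-one (racemic)
Conditions: second-generation Grubbs catalyst RuCl2(=CHPh)(PCy3)(H2IMes) (5 mol%), 9 (4 equiv), CH2Cl2, 40 °C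
Reagents that add atoms: none
Why: Olefin cross-metathesis of two terminal alkenes with the allyl silyl ether in excess; it gives the same chain as in 8 with a terminus that is inert to zerovalent palladium.

Step 6
Reactants: 10 1-[(7E)-9-(tert-butyldimethylsilyloxy)-2-methyl-3-oxonon-7-en-1-yl]piperidin-2-one; 8 (2E)-8-methyl-7-oxo-9-(2-oxopiperidin-1-yl)non-2-en-1-yl acetate
Product: 13 first quinolizidinone silyl ether (racemic), via endocyclic enamine 11 (not isolated), via C-allylated iminium acetate 12 (not isolated)
Conditions: 10 (1.2 equiv), IrCl(CO)(PPh3)2 (1 mol%), (Me2SiH)2O (2 equiv), toluene, rt, then evaporate; 8 (1.0 equiv), Pd(PPh3)4 (5 mol%), MeCN, rt; AcOH (10 equiv), 60 °C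
Reagents that add atoms: none
Why: Three known reaction types are telescoped, namely iridium-catalysed hydrosilylation of the tertiary lactam to the enamine, Tsuji–Trost C-allylation of that enamine at C9 by the π-allylpalladium complex of 8, and acid-mediated intramolecular Mannich closure; C9a forms anti to the C9 chain in the chair, and C1 and C3 equilibrate by enolization to the axial C1 chain and equatorial methyl.

Step 7
Reactants: 13 first quinolizidinone silyl ether
Product: 14 first quinolizidinone allylic alcohol (racemic)
Conditions: Bu4NF, AcOH, THF, rt
Reagents that add atoms: none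
Why: Fluoride desilylation buffered with AcOH so that the β-amino ketone meets no basic fluoride; any silyl ether already lost under the acidic Mannich conditions converges on the same alcohol.

Step 8
Reactants: 14 first quinolizidinone allylic alcohol
Product: 15 first quinolizidinone allylic acetate (racemic)
Conditions: Ac2O, pyridine, DMAP (cat.), CH2Cl2, 0 °C → rt
Reagents that add atoms: acetic anhydride, CC(=O)OC(C)=O
Why: DMAP-catalysed O-acetylation of the primary allylic alcohol; the tertiary amine, lactam and ketones offer no other acylable site.

Step 9
Reactants: 15 first quinolizidinone allylic acetate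
Product: 18 tetradehydropetrosin A (meso E,E-diene macrocycle), via enamine acetate 16 (not isolated), via macrocyclic iminium acetate 17 (not isolated)
Conditions: IrCl(CO)(PPh3)2 (2 mol%), (Me2SiH)2O (2 equiv), toluene, rt, then evaporate; syringe-pump addition to Pd(PPh3)4 (10 mol%), MeCN, 50 °C (1 mM); AcOH (20 equiv), 60 °C; chromatography
Reagents that add atoms: none
Why: Proposed new method: hydrosilylation of the lactam carbonyl C9a′ and loss of silanol gives the enamine N5′–C9a′=C9′ (16), whose β-carbon C9′ attacks the CH2 terminus of the π-allylpalladium cation that zerovalent palladium forms from the allylic acetate, closing a 20-membered ring and leaving the iminium N5′=C9a′ (17); AcOH then lets the enol C1′=C2′ of the ketone arm add to C9a′, a transannular Mannich reaction that contracts the large ring to the 16-membered carbocycle and creates the second piperidinone ring. The closest known reaction types are the Tsuji–Trost α-allylation of aldehyde-derived enamines (intermolecular and for five- and six-membered rings), palladium-catalysed macrocyclic allylation by stabilised carbanions and the Mannich closure of 1-(3-oxoalkyl)-Δ1-piperideinium ions; a neutral enamine as the ring-closing partner of a macrocyclic allylation has not been shown. The macrocycle closes at the unsubstituted allyl terminus with the alkene inside the ring (attack at the inner carbon would give an 18-membered ring with a vinyl branch), and the piperidinone closes through a 6-(enolendo)-endo-trig chair. C9′ stays mobile through iminium–enamine tautomerism until the Mannich step, C9a′ is set by attack anti to the C9′ chain (H9′ trans to H9a′), and C1′ and C3′ settle by acid enolization to the axial C1′ chain and equatorial methyl, the arrangement that avoids the peri (syn-pentane) clash between the C1′ and C9′ chains. Nothing in the substrate biases the pairing of the new half with the remote first half, so the centrosymmetric diene 18 is separated by chromatography from its C2-symmetric diastereomer, which is returned to the AcOH equilibration (retro-Mannich, enamine, Mannich). The step needs C- over N-allylation (N-allyl ammonium ions re-ionise under zerovalent palladium, the C–C bond does not), ring closure over oligomerisation (slow addition at high dilution) and lactam over ketone reduction (the known preference of this iridium/disiloxane pair for tertiary amides).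

Step 10
Reactants: 18 tetradehydropetrosin A
Product: 19 petrosin A
Conditions: H2 (1 atm), 10% Pd/C, EtOAc, rt
Reagents that add atoms: none
Why: Heterogeneous catalytic hydrogenation of the two disubstituted alkenes under neutral conditions; ketones and tertiary amines are inert to Pd/C at 1 atm, and without acid or base neither enolization nor retro-Mannich cleavage can disturb the eight stereocentres.

Compound list
1 | piperidin-2-one | O=C1CCCCN1 | starting material
2 | methyl methacrylate | C=C(C)C(=O)OC | starting material
3 | methyl 2-methyl-3-(2-oxopiperidin-1-yl)propanoate; racemic | COC(=O)C(C)CN1CCCCC1=O | intermediate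
4 | N-methoxy-N,2-dimethyl-3-(2-oxopiperidin-1-yl)propanamide; racemic | CON(C)C(=O)C(C)CN1CCCCC1=O | intermediate
5 | pent-4-en-1-ylmagnesium bromide (THF solution) | C=CCCC[Mg]Br | starting material
6 | 1-(2-methyl-3-oxooct-7-en-1-yl)piperidin-2-one; racemic | C=CCCCC(=O)C(C)CN1CCCCC1=O | intermediate
7 | (Z)-but-2-ene-1,4-diyl diacetate | CC(=O)OC/C=C\COC(C)=O | starting material
8 | (2E)-8-methyl-7-oxo-9-(2-oxopiperidin-1-yl)non-2-en-1-yl acetate; racemic | CC(=O)OC/C=C/CCCC(=O)C(C)CN1CCCCC1=O | intermediate
9 | allyloxy(tert-butyl)dimethylsilane | C=CCO[Si](C)(C)C(C)(C)C | starting material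
10 | 1-[(7E)-9-(tert-butyldimethylsilyloxy)-2-methyl-3-oxonon-7-en-1-yl]piperidin-2-one; racemic | CC(C)(C)[Si](C)(C)OC/C=C/CCCC(=O)C(C)CN1CCCCC1=O | intermediate
11 | endocyclic enamine: 10 with the lactam reduced to a 1,2,3,4-tetrahydropyridine (N–CH=CH) | CC(C)(C)[Si](C)(C)OC/C=C/CCCC(=O)C(C)CN1CCCC=C1 | intermediate
12 | C-allylated iminium acetate: 2,3,4,5-tetrahydropyridinium ion from 11 carrying at C3 the (2E)-8-methyl-7-oxo-9-(2-oxopiperidin-1-yl)non-2-en-1-yl chain of 8 | CC(C)(C)[Si](C)(C)OC/C=C/CCCC(=O)C(C)C[N+]1=CC(C/C=C/CCCC(=O)C(C)CN2CCCCC2=O)CCC1.CC(=O)[O-] | intermediate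
13 | first quinolizidinone silyl ether: trans-fused 3-methylquinolizidin-2-one; C9 carries (equatorial; H9 trans to H9a) the (2E)-8-methyl-7-oxo-9-(2-oxopiperidin-1-yl)non-2-en-1-yl chain; C1 carries (axial; H1 cis to H9a; trans to the equatorial 3-methyl) the (3E)-5-(tert-butyldimethylsilyloxy)pent-3-en-1-yl chain; racemic; open-chain CHMe as both epimers | C[C@@H]1CN2CCC[C@H](C/C=C/CCCC(=O)C(C)CN3CCCCC3=O)[C@H]2[C@@H](CC/C=C/CO[Si](C)(C)C(C)(C)C)C1=O | intermediate
14 | first quinolizidinone allylic alcohol: 13 with OH in place of the silyl ether | C[C@@H]1CN2CCC[C@H](C/C=C/CCCC(=O)C(C)CN3CCCCC3=O)[C@H]2[C@@H](CC/C=C/CO)C1=O | intermediate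
15 | first quinolizidinone allylic acetate: the acetate of 14 | C[C@@H]1CN2CCC[C@H](C/C=C/CCCC(=O)C(C)CN3CCCCC3=O)[C@H]2[C@@H](CC/C=C/COC(C)=O)C1=O | intermediate
16 | enamine acetate: 15 with the lactam reduced to a 1,2,3,4-tetrahydropyridine | C[C@@H]1CN2CCC[C@H](C/C=C/CCCC(=O)C(C)CN3CCCC=C3)[C@H]2[C@@H](CC/C=C/COC(C)=O)C1=O | intermediate
17 | macrocyclic iminium acetate: 20-membered ring closed between C9′ of the tetrahydropyridinium ring and the former CH2OAc carbon; C9′ undefined | C[C@@H]1CN2CCC[C@H](C/C=C/CCCC(=O)C(C)C[N+]3=CC4CCC3)[C@H]2[C@@H](CC/C=C/C4)C1=O.CC(=O)[O-] | intermediate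
18 | tetradehydropetrosin A: petrosin A with E double bonds between the second and third bridge carbons counted from C9 and from C9′; meso (centrosymmetric); each half configured as in 13 | C[C@@H]1CN2CCC[C@@H]3C/C=C/CC[C@@H]4C(=O)[C@@H](C)CN5CCC[C@@H](C/C=C/CC[C@@H](C1=O)[C@H]32)[C@H]45 | intermediate
19 | petrosin A: meso bis-quinolizidin-2-one; in each half H9 trans to H9a, H1 cis to H9a, 3-methyl trans to the C1 bridge; the two halves are mirror images | C[C@@H]1CN2CCC[C@@H]3CCCCC[C@@H]4C(=O)[C@@H](C)CN5CCC[C@@H](CCCCC[C@@H](C1=O)[C@H]32)[C@H]45 | target

Total step count: 10. Longest linear sequence: 9 (steps 1, 2, 3, 5, 6, 7, 8, 9, 10; step 4 is the branch that supplies 8).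

Steps most likely to fail

Step 9. The enamine may oligomerise instead of closing the ring, may attack the inner allyl carbon, or may decay before it meets the allyl complex. The fallback uses known reactions only and sets out from 6. Used in place of 10 in the step 6 sequence with 8, compound 6 should give the butenyl quinolizidinone F1. The same three operations on the lactam of F1, with allyl acetate as the electrophile (intermolecular Tsuji–Trost allylation of the enamine, then AcOH), should give the allyl butenyl bis-quinolizidinone F2, the unlike pairing being separated by chromatography. Ring-closing metathesis of its bis-ammonium salt (TsOH·H2O 2 equiv, first-generation Grubbs catalyst RuCl2(=CHPh)(PCy3)2, CH2Cl2, 40 °C, 1 mM, then NaHCO3) should give the macrocyclic diene F3 as an E/Z mixture at the new alkene. Hydrogenation under the step 10 conditions comes back to the route at 19.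

Step 6. The ketone may be reduced beside the lactam during hydrosilylation, or the keto-enamine may self-condense before allylation. The fallback sets out from 10. Ketalisation with 1,2-bis(trimethylsilyloxy)ethane and Me3SiOTf (cat.) in CH2Cl2 at −78 °C should give the dioxolane F4. The same reduction and palladium-catalysed allylation with 8 should give the ketal-protected iminium acetate F5. Treatment with 2 M aq. HCl in THF at 50 °C, then NaHCO3, unmasks the ketone, removes the silyl ether and triggers the Mannich closure, so the sequence comes back at 14 and step 7 is skipped.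

Step 3. The Grignard reagent may deprotonate α to the Weinreb amide, leading to β-elimination of the lactam anion (retro-aza-Michael), or may add competitively to the lactam carbonyl. The fallback sets out from 5. Addition to methacrolein (THF, −78 °C) should give 2-methylocta-1,7-dien-3-ol F6. Oxidation with MnO2 (CH2Cl2, rt) should give 2-methylocta-1,7-dien-3-one F7. Base-catalysed aza-Michael addition of 1 (t-BuOK cat., THF, 0 °C) comes back at 6, so steps 1 and 2 are skipped.

Further compounds
F1 | step 9 | butenyl quinolizidinone: as 13 but with a but-3-en-1-yl chain at C1 | C[C@@H]1CN2CCC[C@H](C/C=C/CCCC(=O)C(C)CN3CCCCC3=O)[C@H]2[C@@H](CCC=C)C1=O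
F2 | step 9 | allyl butenyl bis-quinolizidinone: both quinolizidinones formed, allyl at C9′, but-3-en-1-yl at C1, unlike pairing of the halves | C[C@@H]1CN2CCC[C@H](C/C=C/CC[C@@H]3C(=O)[C@@H](C)CN4CCC[C@@H](CC=C)[C@H]34)[C@H]2[C@@H](CCC=C)C1=O
F3 | step 9 | macrocyclic diene from ring-closing metathesis: as 18 but E/Z at the alkene of the C9′ bridge | C[C@@H]1CN2CCC[C@@H]3C/C=C/CC[C@@H]4C(=O)[C@@H](C)CN5CCC[C@@H](CC=CCC[C@@H](C1=O)[C@H]32)[C@H]45
F4 | step 6 | dioxolane of 10 (ketone as ethylene ketal) | CC(C)(C)[Si](C)(C)OC/C=C/CCCC1(OCCO1)C(C)CN2CCCCC2=O
F5 | step 6 | ketal-protected C-allylated iminium acetate (12 with the ketone of the N-arm as ethylene ketal) | CC(C)(C)[Si](C)(C)OC/C=C/CCCC1(OCCO1)C(C)C[N+]2=CC(C/C=C/CCCC(=O)C(C)CN3CCCCC3=O)CCC2.CC(=O)[O-]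
F6 | step 3 | 2-methylocta-1,7-dien-3-ol (racemic) | C=CCCCC(O)C(C)=C
F7 | step 3 | 2-methylocta-1,7-dien-3-one | C=CCCCC(=O)C(C)=C
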